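In a closed, stirred vessel an electrophile is consumed by a nucleophile while a gas feeds in a base, and I wanted the charge of nucleophile.

    electrophile ⇌ dormant form (K1 = 1.41, k1 = 0.00563 min⁻¹)
    electrophile + nucleophile → acid set free + target (k2 = 0.00454 M⁻¹ min⁻¹)
    nucleophile + acid set free ⇌ protonated nucleophile, settled at all times (K3 = 538 M⁻¹)
    gas ⇌ free base, rate k4*(csat - [free base]) (k4 = 0.00706 min⁻¹, csat = 200 mM)
    2 nucleophile → self-condensation product (k5 = 2.33 × 10⁻⁴ M⁻¹ min⁻¹)
    acid set free + free base ⇌ salt of the base, settled at all times (K6 = 3.00 × 10⁵ M⁻¹)

electrophile 0.72 M; gas 200 mM (held); time 40 h

* the concentration of nucleophile at which the part of the electrophile that has reacted at 40 h is just 80%, in M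

- for a step with 2 of a species take k times the square, and two of it per event
- at the start none of free base is dissolved
- the amount of nucleophile is what is sought; it is there from the start
- run time (flask): 40 h

I read the level on free electrophile, which had to fall to 20.0% of its charge. I built the flask up one step at a time. Since ln[electrophile] falls at k2[nucleophile], I replaced the curve by its time mean. Taking the fall as exponential, a drop x with mean m needs a start of x/(1 − exp(−x/m)).

With the main step alone:

mean = 0.148 M, x = 0.576 M, start = 0.588 M

The exact second-order law puts that charge at 77.2% reacted, so the start reckoned from the mean came out slightly low.

Next came dormancy. The exchange relaxes at 0.00962 min⁻¹, faster than the main step's 0.00267 min⁻¹ at the start, so I held the electrophile at its free share 0.415, the part 1/(1 + K1) of the pool of electrophile and dormant form. The dormant form is the resting state, and the pool had to fall to 0.347 M: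

mean = 0.161 M, x = 0.373 M, start = 0.414 M

Self-condensation then takes two nucleophile per event, at k5[nucleophile]², and I integrated that along the exponential fall:

loss = 0.0411 M, start = 0.449 M

The gas offers 3.39 M of free base at full transfer, far more than that acid, so I took protonated nucleophile as handed back.

The forecast said 0.94 M, twice my figure, on its own reading: “I took "reacted" to mean converted to target”.

The simulation gave 0.447 M, and the forecast stood twice that. At 40.0 h in this flask, electrophile had a half-life of 2.1 h by the forward step to the dormant form, far shorter than the 54 h by the main step. Dividing that main-step half-life by the free share 0.415 puts the half-life of the pool of electrophile and dormant form in this flask, at that time and under the main step, at 130 h.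

The numbers are assumed; the result is computed.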